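The target in the earlier runs stops near the reagent charge: 36.7% in the alpha run with 0.35 equiv, and 70.4% in the gamma run with 0.70 equiv. In those two runs reagent is therefore the limiting reagent of the second step, and whatever it cannot carry on stays as intermediate. For the asked flask, one minus its equivalents gives 30.0%, and this is the remainder, the share of the substrate charged that the reagent cannot take on to target.

| flask | substrate | reagent | free catalyst | second catalyst | remark | time |
|---|---|---|---|---|---|---|
| alpha | 0.11 M | 0.35 equiv | 0.082 mol% | 0.05 mol% | run made earlier |  |
| eta | 0.11 M | 1.4 equiv | 0.082 mol% | 0.05 mol% | run made earlier |  |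
| gamma | 0.11 M | 0.70 equiv | 0.12 mol% | 0.05 mol% | run made earlier |  |
| flask | 0.11 M | 0.700 equiv | 0.082 mol% | 0.05 mol% |  | 2.5 d |

| run | time / h | intermediate / % | target / % |
|---|---|---|---|
| alpha | 1.00 | 30.3 | 2.9 |
| alpha | 2.50 | 50.6 | 13.4 |
| alpha | 8.00 | 64.8 | 30.8 |
| alpha | 20.0 | 63.8 | 35.1 |
| alpha | 50.0 | 65.6 | 36.7 |
| eta | 1.00 | 21.0 | 11.4 |
| eta | 2.50 | 25.7 | 33.5 |
| eta | 8.00 | 9.7 | 84.5 |
| eta | 20.0 | 0.6 | 100.3 |
| eta | 50.0 | 1.5 | 99.6 |
| gamma | 1.00 | 35.9 | 9.0 |
| gamma | 2.50 | 49.8 | 27.4 |
| gamma | 8.00 | 40.9 | 58.9 |
| gamma | 20.0 | 31.0 | 71.0 |
| gamma | 50.0 | 32.5 | 70.4 |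

(each reading ± 1 percentage point)

* time, not beyond 2.5 d, at which the flask holds most intermediate
* the amount of intermediate, in percent of the substrate charged, at that time

- the numbers in the tables scatter by 1 percentage point (one standard deviation)

Two of us disagreed about this flask. The first read it as an alpha run with more reagent. In the alpha run, [intermediate] came to rest at 65.6%, against a remainder of 65.0%, so this view puts the best at the remainder, at the end.

Gamma did overshoot, with 49.8% at 2.50 h and 32.5% at 50.0 h, but gamma carries 0.12 mol% of free catalyst against the 0.082 mol% of the asked flask, so the first view set it aside. From the readings at 1.00 h, the substrate half-life is 1.16 h in gamma, shorter than the 1.72 h read in alpha, whose free catalyst the asked flask shares.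

I took the other side. Gamma's reading at 2.50 h stands 20 percentage points above the remainder, and if that height shrinks in step with the substrate half-life, my own estimate for the asked flask is about 43.4%. The forecast, stepped by hand, also expects a hump: 43.3% at 0.175 d, “so the peak is transient”.

The flask holds most intermediate at 0.168 d, with 42.4%, which is 12 points above the remainder. At 0.0731 d the flask makes intermediate 1.71 times faster than it uses it up, with a substrate half-life of 0.073 d by the first step, shorter than the 0.089 d of the intermediate by the second step. That second half-life is short against 2.5 d, and [intermediate] stands at 30.0% at the end, the remainder, with 0% of the reagent left. The first view holds in a neighbour of this flask with 0.420 equiv of reagent: its remainder is 58.0%, and its best equals what stands at its end, 58.0%.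

    substrate + free catalyst → free catalyst + intermediate (k = 1.22 M⁻¹ s⁻¹)
    reagent + second catalyst + intermediate → second catalyst + target (k = 26.6 M⁻² s⁻¹)

Readings and results stem from a simulated flask on assumed constants, noise included.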